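(Readings and results were generated by integration on assumed constants; scatter was added.)

How many links does the green flask hold at 4.0 h, and which move can still add more than 2 percentage points?

| flask | first end groups | second end groups | temperature | remark | time |
|---|---|---|---|---|---|
| green | 29 mM | 1 equiv | 40 °C | the very flask that is asked about, followed so far |  |
| ochre | 19 mM | 1 equiv | 25 °C | run made earlier |  |
| flask | 29 mM | 1.00 equiv | 40 °C |  | 4.0 h |

| run | time / h | links / % | first end groups / % |
|---|---|---|---|
| green | 0.333 | 58.1 | 41.8 |
| green | 0.667 | 69.0 | 30.7 |
| green | 1.50 | 74.9 | 25.5 |
| green | 4.00 | 76.3 | 23.4 |
| ochre | 0.667 | 47.0 | 53.7 |
| ochre | 1.33 | 62.1 | 38.3 |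
| ochre | 3.00 | 74.1 | 25.4 |
| ochre | 8.00 | 81.0 | 19.1 |

(standard deviation of a reading: 0.3 percentage points)

- ash: at 4.0 h take out 90% of the links then present, then wait 2.0 h
- elm: at 4.0 h add second end groups, 50.0% of the amount charged, then wait 2.0 h
- larch: change nothing and wait 2.0 h more
- oak: at 4.0 h raise the temperature by 15 K, then wait 2.0 h

- links, in percent of the first end groups first charged, at 4.0 h
- the option that brings most further links ("none" if no option brings more than 2 percentage points) (ash / elm / larch / oak / none)
- links present, with what was taken out counted in, in percent of the first end groups first charged, after elm
- links present, with what was taken out counted in, in percent of the first end groups first charged, after oak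

- what is taken out of links is counted as made
- the numbers in the tables scatter with a standard deviation of 0.3 percentage points
- what may be going on: first end groups + second end groups -> links; second end groups -> decomposed reagent
- additions bring no volume worth counting

The card's steps run one way, so I read green's level, with first end groups left over, as second end groups lost to both steps. Let a be the free first end groups and b the free second end groups, both as fractions of the charge. Each link costs one second end group plus a further w/a lost to decomposition, where w is the waste ratio: decomposition constant over coupling constant times charge, the inverse of a selectivity factor. Summed from equal charges, this gives b = a + w·ln a, so at b = zero, w = a/ln(1/a). Green's last readings put a at 23.5%, so w is 0.163.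

Now the curve. Between green's first two readings the product a·b falls from 0.115 to 0.0352. Dividing the fall in a by the logarithmic mean of that product gives a starting slope of 4.92 /h, and decomposition is then 0.801 /h. The knee lies near 1.50 h, where the balance leaves b at 2.92%. Beyond it b dies at 1.96 /h, which leaves 0.0217% at 4.0 h. The level is therefore 76.4% links. Each link takes one second end group, so that remainder caps the further links from larch, ash and oak, and the remainder is less than the margin.

Elm restarts the balance from a = 23.5% with b = 50.0%. Run to b = zero, it ends at a ceiling of 96.3% links. But the wait is 2.0 h, so I reckon the end from the area under b against time. With a taken midway between its start and its ceiling value, b falls at the decomposition rate plus the starting slope times a, about 1.47 /h, and the area is 0.322 h. The first end groups shrink by the exponential of starting slope times area, which brings me to about 95.2%.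

The forecast says 76.4% now, elm as the best move, 95.2% after elm and 76.5% after oak, on the ground that “Waiting, heating or removing links therefore gains nothing”.

The flask gives 76.2%, with 0.0118% of the second end groups free. The best move is elm, at 19 points against 0.0068 points for larch and 0 points for oak. Elm ends at 95.3%, below the ceiling, and oak at 76.2%.

    first end groups + second end groups → links (k = 0.0480 /M/s, Ea = 44.0 kJ/mol)
    second end groups → decomposed reagent (k = 2.30 × 10⁻⁴ /s, Ea = 86.0 kJ/mol)
    (constants at 40 °C)

A neighbouring flask has 0.400 equiv of second end groups, with temperature and first end groups as here, so w carries over. Its balance at b = zero, solved by repeated substitution, leaves a = 66.7%, hence 33.3% links, or 83.2% of its second end groups charged. At 4.00 h that flask holds 33.3% links and 66.7% first end groups, with 0% of the second end groups free.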